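Read two constants from the runs, counting every amount as a fraction of its charge.

| setting | amber | ochre | flask |
|---|---|---|---|
| starting material | 24 mM | 24 mM | 24 mM |
| reagent | 72 mM | 140 mM | 72.0 mM |
| free catalyst | 24 µM | 24 µM | 24 µM |
| remark | the very flask that is asked about, followed so far | run made earlier |  |
| time |  |  | 8.0 min |

- amber (time / min: target / %, starting material / %): 0.500: 4.7, 93.3; 1.00: 7.0, 86.2; 2.00: 10.1, 70.3; 3.00: 11.3, 56.9; 6.00: 13.8, 26.6
- ochre (time / min: target / %, starting material / %): 0.250: 3.5, 95.3; 0.500: 7.0, 89.7; 0.833: 9.8, 82.8; 1.50: 12.9, 68.1; 3.00: 17.3, 41.4

(each reading ± 0.3 percentage points)

- Friday's: at 8.0 min add free catalyst, 100% of the amount charged, then wait 8.0 min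
- Thursday's: at 8.0 min add reagent, 100% of the amount charged, then wait 8.0 min
- Saturday's: at 8.0 min take out 90% of the by-product then present, then wait 8.0 min
- Sunday's: change nothing and wait 8.0 min more

- what is added takes up no volume worth counting

1. target, in percent of the starting material first charged, at 8.0 min
2. which option adds most target ("none" when 2 percentage points or less is all one gets) (Friday's / Thursday's / Saturday's / Sunday's / none)
3. target present, in percent of the starting material first charged, after Saturday's
4. target present, in percent of the starting material first charged, after Sunday's

1. Suppose each target lost takes one starting material with it. Then half the sum of starting-material loss and target gain is target made, and half their difference is target eaten.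

2. Divide by the mean amounts. The amber run from 3.00 min to 6.00 min gives an eating constant of 0.884 /min and a making constant of 0.131 /min. The ochre run from 1.50 min to 3.00 min reads 0.899 /min and 0.189 /min. So the ochre run, with more reagent and read earlier, shows eating about the same and making faster.

3. Turn these into times. Target is eaten in 1.13 min at a full charge of starting material. The amber run's late pseudo-first-order loss, 0.253 /min, takes starting material in 3.95 min. Making takes 7.63 min. Eating at a full charge is quicker than making. In this reckoning both scale with starting material, so with the catalyst taken as steady their ratio gives a level for target.

4. Making equals eating at the target ceiling, the making constant over the eating constant, here a reading from the amber run: 14.8%. With the catalyst steady, the net share of starting material lost that reaches target is (ceiling − target) over (ceiling + target).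

5. My reckoning for the flask at 8.0 min: starting material 16.0%, target just under the ceiling, so I expect Sunday's to stay inside the margin of 2 percentage points. The two constants say nothing of by-product, so I count Saturday's the same. If making follows catalyst, Friday's doubles the ceiling, the share starts at a third, and that first share on the starting material left gives 5.3 points. Thursday's, taken at the ochre ceiling 21.1%, gives by its first share 2.8 points. I choose Friday's.

6. The forecast gave 14.4%, 17% after Saturday's and 15% after Sunday's, and said “Saturday's is best”.

7. The flask gives 13.7% at 8.0 min, and Friday's adds 6.2 points, but Thursday's changes target by −3 points, and Saturday's and Sunday's each end at 10.3%. My steady ceiling parts from the flask here. At 2.59 min target is made 1.23 times as fast as it is used, while at 8.00 min 29.1% of the catalyst can still turn over, with spent catalyst at 70.9%.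

    catalyst intermediate C → free catalyst + target (k = 23.0 /s)
    starting material + target → side product (k = 0.650 /M/s)
    catalyst intermediate A ⇌ by-product + catalyst intermediate B (K = 0.0200 M, k = 17.0 /s)
    crystals ⇌ by-product, rate k4*(cs4 - [by-product]) while solid is left; crystals form when [by-product] > cs4 (solubility = 0.760 mM, k = 0.440 /s)
    reagent + free catalyst ⇌ catalyst intermediate A (K = 2.90 /M, k = 150 /M/s)
    catalyst intermediate B → spent catalyst (k = 0.0140 /s)
    starting material + catalyst intermediate B ⇌ catalyst intermediate C (K = 37.0 /M, k = 81000 /M/s)

8. For the neighbour with 0.014 mM of free catalyst, the ceiling, if making follows catalyst, scales to 8.64%. That neighbour reaches 6.26% at 8.0 min, with 39.9% of its starting material left.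

Readings and results stem from a simulated flask with constants of no real substance.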